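(Readings and results stem from a simulated flask for an exercise.)

I decide to read these flasks by one number: what Z can still do once L has taken its share.

| flask | G | Z | L | remark | time |
|---|---|---|---|---|---|
| beta | 0.050 M | 0.035 M | 0.010 M | run made earlier |  |
| zeta | 0.050 M | 0.47 M | 0.010 M | run made earlier |  |
| alpha | 0.050 M | 0.075 M | 0.0076 M | run made earlier |  |
| grey | 0.080 M | 0.0250 M | 0.0150 M |  | 20 min |
| violet | 0.080 M | 0.300 M | 0.00600 M |  | 20 min |
| green | 0.050 M | 0.0750 M | 0.0100 M |  | 20 min |
| blue | 0.050 M | 0.0400 M | 0.00300 M |  | 20 min |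
| teal | 0.012 M | 0.0750 M | 0.0100 M |  | 20 min |

| run | time / min | D / % | G / % |
|---|---|---|---|
| beta | 1.00 | 1.6 | 86.2 |
| beta | 2.00 | 5.3 | 75.4 |
| beta | 4.00 | 10.7 | 63.5 |
| beta | 8.00 | 18.7 | 50.6 |
| beta | 15.0 | 20.4 | 42.6 |
| zeta | 1.00 | 12.8 | 8.7 |
| zeta | 2.00 | 27.5 | 0.2 |
| zeta | 4.00 | 48.0 | 0.6 |
| zeta | 8.00 | 62.2 | 0 |
| zeta | 15.0 | 58.6 | 0 |
| alpha | 3.00 | 16.1 | 39.1 |
| alpha | 6.00 | 33.0 | 18.8 |
| alpha | 8.00 | 40.2 | 13.5 |
| alpha | 12.0 | 45.9 | 7.2 |
| alpha | 15.0 | 45.7 | 3.9 |

(each reading ± 0.5 percentage points)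

- in percentages every species weighs as the G in it: one E counts as two
- on the list of suspects stand: G + Z -> X; X -> D; G + X -> E; Z + L -> J; D <-> Q

* the flasks by amount of D, in percent of the G charged, highest first, at 20 min (grey / violet / green / blue / teal)
* the amount of D, in percent of the G charged of the flask you put first, at 20 min
* the amount of D, in percent of the G charged of the flask you put last, at 20 min

The suspects are G + Z → X, X → D, G + X → E, Z + L → J and D ⇌ Q. I follow a flask slowly.

In the first instants L and G both call on Z. I bet that L takes its part first, one Z for each L. For teal, Z charged minus L charged, as a fraction of the G charged, then comes to 5.42; this is the spare Z.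

In the middle of zeta, G runs ahead of D. In zeta at 2.00 min, G reads 0.2% while D reads 27.5%, so 72.3% of the charge stands as neither at that reading, and I read X → D as the slower stage in zeta. While G and X stand together, G + X → E can take a second G. This fits beta, which by 15.0 min has used 57.4% of its G on a spare Z of 0.500.

At the end of zeta D sags: it falls from 62.2% at 8.00 min to 58.6% at 15.0 min, a drop of 3.6 percentage points, which I give to D ⇌ Q.

The crossing shows in the G left at the last reading:

beta: spare Z 0.500, G 42.6%, D 20.4%

alpha: spare Z 1.35, G 3.9%, D 45.7%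

zeta: spare Z 9.20, G 0%, D 58.6%

Between beta and alpha, Z stops being the limiting reagent. The new flasks stand thus:

teal 5.42, violet 3.67, green 1.30, blue 0.740, grey 0.125

I commit to that order. Teal's spare Z lies between alpha's and zeta's, so I put its D between their last readings. Grey's spare Z is below beta's, so I scale beta's last D down in proportion:

D(grey) ≈ 20.4% × 0.125 / 0.500 = 5.10%

The forecast reads teal > green > violet > blue > grey, with 49% (44% to 55%) first and 4% (2% to 8%) last, seeing in grey “only about 0.010 M Z left”, and it puts green above violet where I do the reverse.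

The flasks give teal > violet > green > blue > grey, with 54.0% in teal and 4.86% in grey.

    G + Z → X (k = 0.0940 M⁻¹ s⁻¹)
    X → D (k = 0.00380 s⁻¹)
    G + X → E (k = 0.0440 M⁻¹ s⁻¹)
    Z + L → J (k = 0.880 M⁻¹ s⁻¹)
    D ⇌ Q (K = 1.60, k = 9.20 × 10⁻⁴ s⁻¹)

In teal, half of the turnover of Z + L to J is done by 0.183 min, while the half-life of G by G + Z to X alone, at the charged amounts, is 1.6 min, and at 1.88 min Z goes into X at 34 times its rate into J. That is the sequence my spare Z assumes, and teal's stands at 5.42. With teal's Z lowered to 0.030 M, spare Z falls to 1.67, and D stands at 41.8%, beside green's 42.8% at 1.30.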